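**Retrosynthetic overview**
- The target comes from a 4‑bromocyclohexanone by equatorial methyl addition at C1 and desilylation; the C4 bromide comes from an axial C4 alcohol by SN2 inversion.
- The only ring is closed last, at C2–C3. The α‑carbon of the C1 ketone (as a methyl enol ether, donor) attacks the α‑carbon of the C4 carbinol, which is presented as a (Z)‑trisubstituted epoxide, i.e. an α‑hydroxy‑carbenium (a2, enolonium‑type) synthon. The two enolate‑type carbons of the dissonant 1,4‑O,O pattern are thereby joined, and C2, C3 and C4 are set together.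
- The acyclic epoxy enol ether comes from the 2‑methoxyallyl anion of a linalool‑derived enol ether and an epoxyneryl iodide (Sharpless epoxidation of nerol).
- The enol ether comes from the ozonolysis lactol of (S)‑linalool and the acetyl‑anion equivalent Ph3P=C(OMe)CH3, which turns the aldehyde carbon into C2 and brings in C1 and C6 as a masked ketone.

Assumption: (S)‑(+)‑linalool is bought enantiopure; ring atoms are numbered as in the cyclohexanol name of the target (C1 carbinol, C2 side chain, C3 quaternary, C4 CHBr).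

**Step 1**
Reactants: 1 (S)‑linalool, (3S)‑3,7‑dimethylocta‑1,6‑dien‑3‑ol
Product: 2 (5S)‑5‑ethenyl‑5‑methyloxolan‑2‑ol (lactol, anomer mixture; ring form of (4S)‑4‑hydroxy‑4‑methylhex‑5‑enal)
Conditions: O3 (1 equiv), CH2Cl2–MeOH, −78 °C; Me2S
Reagents that add atoms: ozone, [O-][O+]=O
Why: Chemoselective ozonolysis of the electron‑rich trisubstituted alkene (the vinyl group next to the oxygenated quaternary carbon is much slower); the carbinol stereocentre is untouched and the hydroxy aldehyde closes to the lactol.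

**Step 2**
Reactants: 2 (5S)‑5‑ethenyl‑5‑methyloxolan‑2‑ol
Product: 4 triethyl{[(3S)‑7‑methoxy‑3‑methylocta‑1,6‑dien‑3‑yl]oxy}silane (E/Z mixture), via lithium alkoxide 3 (not isolated)
Conditions: MeOCH2PPh3Cl, n‑BuLi, THF, 0 °C; MeI; n‑BuLi, −78 °C; 2, −78 °C to rt; TESOTf, 2,6‑lutidine, 0 °C
Reagents that add atoms: (methoxymethyl)triphenylphosphonium chloride, COC[P+](c1ccccc1)(c1ccccc1)c1ccccc1.[Cl-]; iodomethane, CI; triethylsilyl trifluoromethanesulfonate, CC[Si](CC)(CC)OS(=O)(=O)C(F)(F)F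
Why: Wittig olefination of the open‑chain aldehyde with the α‑methoxyethylidene ylide, an acetyl‑anion equivalent that joins two carbonyl‑type carbons, followed by O‑silylation of the tertiary alkoxide in the same flask; no stereocentre is formed and the enol ether geometry is reset in step 5.

**Step 3**
Reactants: 5 nerol, (2Z)‑3,7‑dimethylocta‑2,6‑dien‑1‑ol
Product: 6 [(2R,3S)‑3‑methyl‑3‑(4‑methylpent‑3‑en‑1‑yl)oxiran‑2‑yl]methanol
Conditions: Ti(OiPr)4 (10 mol %), D‑(−)‑diethyl tartrate (12 mol %), t‑BuOOH, 4 Å MS, CH2Cl2, −20 °C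
Reagents that add atoms: tert‑butyl hydroperoxide, CC(C)(C)OO
Why: Sharpless asymmetric epoxidation, which touches only the allylic‑alcohol double bond; the D‑tartrate sets both epoxide carbons (2R,3S), and these become C4 and C3 of the ring.

**Step 4**
Reactants: 6 [(2R,3S)‑3‑methyl‑3‑(4‑methylpent‑3‑en‑1‑yl)oxiran‑2‑yl]methanol
Product: 7 (2S,3S)‑2‑(iodomethyl)‑3‑methyl‑3‑(4‑methylpent‑3‑en‑1‑yl)oxirane
Conditions: I2, PPh3, imidazole, Et2O–MeCN, 0 °C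
Reagents that add atoms: iodine, II
Why: Appel‑type iodination (SN2 at the primary carbon) that leaves the epoxide intact; the C2 descriptor changes only through CIP priority.

**Step 5**
Reactants: 4 triethyl{[(3S)‑7‑methoxy‑3‑methylocta‑1,6‑dien‑3‑yl]oxy}silane; 7 (2S,3S)‑2‑(iodomethyl)‑3‑methyl‑3‑(4‑methylpent‑3‑en‑1‑yl)oxirane
Product: 9 triethyl{[(3S,6E)‑7‑methoxy‑3‑methyl‑9‑[(2R,3S)‑3‑methyl‑3‑(4‑methylpent‑3‑en‑1‑yl)oxiran‑2‑yl]nona‑1,6‑dien‑3‑yl]oxy}silane, via 2‑methoxyallyl potassium 8 (not isolated)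
Conditions: s‑BuLi, KOtBu, THF, −78 to −50 °C; 7, −78 °C
Reagents that add atoms: none
Why: Allylic metalation of the methyl enol ether with the mixed s‑BuLi/KOtBu base (known for 2‑methoxypropene) gives an allylpotassium that settles in the endo form and is alkylated by the primary iodide at its unsubstituted terminus (SN2), so the enol ether is rebuilt toward C2 with the side chain cis to the new chain (6E); no stereocentre is touched.

**Step 6**
Reactants: 9 triethyl{[(3S,6E)‑7‑methoxy‑3‑methyl‑9‑[(2R,3S)‑3‑methyl‑3‑(4‑methylpent‑3‑en‑1‑yl)oxiran‑2‑yl]nona‑1,6‑dien‑3‑yl]oxy}silane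
Product: 11 (2S,3S,4R)‑4‑hydroxy‑3‑methyl‑3‑(4‑methylpent‑3‑en‑1‑yl)‑2‑[(3S)‑3‑methyl‑3‑(triethylsilyloxy)pent‑4‑en‑1‑yl]cyclohexan‑1‑one, via oxocarbenium aluminate 10 (not isolated)
Conditions: MeAlCl2 (1.5 equiv), CH2Cl2, −78 °C; aq. NaHCO3
Reagents that add atoms: water, O
Why: Lewis‑acid epoxide–enol ether cyclization (cation–olefin type, Stork–Eschenmoser chair) in which the epoxide is the α‑hydroxy‑carbenium (a2) partner of the enol ether, so two α‑carbons are joined; anti opening at the tertiary carbon inverts C3, the chair carrying the homoprenyl group (from the Z‑epoxide) and the side chain (from the E‑enol ether) both axial sets C2 trans to it, the C4–O bond is retained, and neutral hydrolysis of the oxocarbenium ion gives the ketone without touching C2.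

**Step 7**
Reactants: 11 (2S,3S,4R)‑4‑hydroxy‑3‑methyl‑3‑(4‑methylpent‑3‑en‑1‑yl)‑2‑[(3S)‑3‑methyl‑3‑(triethylsilyloxy)pent‑4‑en‑1‑yl]cyclohexan‑1‑one
Product: 12 (2S,3S,4S)‑4‑bromo‑3‑methyl‑3‑(4‑methylpent‑3‑en‑1‑yl)‑2‑[(3S)‑3‑methyl‑3‑(triethylsilyloxy)pent‑4‑en‑1‑yl]cyclohexan‑1‑one
Conditions: CBr4, PPh3, pyridine, toluene, 50 °C
Reagents that add atoms: carbon tetrabromide, BrC(Br)(Br)Br
Why: Appel reaction; in the chair with both large groups equatorial the C4 hydroxyl is axial, and SN2 displacement with inversion gives the equatorial bromide cis to the C3 methyl.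

**Step 8**
Reactants: 12 (2S,3S,4S)‑4‑bromo‑3‑methyl‑3‑(4‑methylpent‑3‑en‑1‑yl)‑2‑[(3S)‑3‑methyl‑3‑(triethylsilyloxy)pent‑4‑en‑1‑yl]cyclohexan‑1‑one
Product: 14 (1R,2S,3S,4S)‑4‑bromo‑2‑[(3S)‑3‑hydroxy‑3‑methylpent‑4‑en‑1‑yl]‑1,3‑dimethyl‑3‑(4‑methylpent‑3‑en‑1‑yl)cyclohexan‑1‑ol (target), via triethylsilyl ether 13 (not isolated)
Conditions: MeMgBr (3 equiv), THF–toluene, −78 °C; MeOH; TBAF, rt
Reagents that add atoms: methylmagnesium bromide, C[Mg]Br
Why: Grignard 1,2‑addition in which the axial C3 methyl blocks axial attack, so the methyl enters equatorially and the new hydroxyl is axial (1R), cis to the side chain; fluoride then cleaves the silyl ether in the same flask.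

**Compound list**
1 | (S)‑linalool, (3S)‑3,7‑dimethylocta‑1,6‑dien‑3‑ol | C=C[C@@](C)(O)CCC=C(C)C | starting material
2 | (5S)‑5‑ethenyl‑5‑methyloxolan‑2‑ol (anomer mixture) | C=C[C@]1(C)CCC(O)O1 | intermediate
3 | lithium (3S)‑7‑methoxy‑3‑methylocta‑1,6‑dien‑3‑olate (E/Z mixture) | [Li+].C=C[C@@](C)([O-])CCC=C(C)OC | intermediate
4 | triethyl{[(3S)‑7‑methoxy‑3‑methylocta‑1,6‑dien‑3‑yl]oxy}silane (E/Z mixture) | C=C[C@@](C)(O[Si](CC)(CC)CC)CCC=C(C)OC | intermediate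
5 | nerol, (2Z)‑3,7‑dimethylocta‑2,6‑dien‑1‑ol | CC(C)=CCC/C(C)=C\CO | starting material
6 | [(2R,3S)‑3‑methyl‑3‑(4‑methylpent‑3‑en‑1‑yl)oxiran‑2‑yl]methanol | OC[C@H]1O[C@@]1(C)CCC=C(C)C | intermediate
7 | (2S,3S)‑2‑(iodomethyl)‑3‑methyl‑3‑(4‑methylpent‑3‑en‑1‑yl)oxirane | IC[C@H]1O[C@@]1(C)CCC=C(C)C | intermediate
8 | potassium 2‑methoxyallyl species of 4 (endo form, carbanion drawn at the former methyl) | C=C[C@@](C)(O[Si](CC)(CC)CC)CC/C=C(/OC)[CH2-].[K+] | intermediate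
9 | triethyl{[(3S,6E)‑7‑methoxy‑3‑methyl‑9‑[(2R,3S)‑3‑methyl‑3‑(4‑methylpent‑3‑en‑1‑yl)oxiran‑2‑yl]nona‑1,6‑dien‑3‑yl]oxy}silane | C=C[C@@](C)(O[Si](CC)(CC)CC)CC/C=C(/OC)CC[C@H]1O[C@@]1(C)CCC=C(C)C | intermediate
10 | cyclized O‑methyl oxocarbenium ion at C1 with the C4 oxygen bound to aluminium (zwitterion) | C=C[C@@](C)(O[Si](CC)(CC)CC)CC[C@H]1[C@](C)(CCC=C(C)C)[C@H](O[Al-](C)(Cl)Cl)CCC1=[O+]C | intermediate
11 | (2S,3S,4R)‑4‑hydroxy‑3‑methyl‑3‑(4‑methylpent‑3‑en‑1‑yl)‑2‑[(3S)‑3‑methyl‑3‑(triethylsilyloxy)pent‑4‑en‑1‑yl]cyclohexan‑1‑one | C=C[C@@](C)(O[Si](CC)(CC)CC)CC[C@H]1[C@](C)(CCC=C(C)C)[C@H](O)CCC1=O | intermediate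
12 | (2S,3S,4S)‑4‑bromo‑3‑methyl‑3‑(4‑methylpent‑3‑en‑1‑yl)‑2‑[(3S)‑3‑methyl‑3‑(triethylsilyloxy)pent‑4‑en‑1‑yl]cyclohexan‑1‑one | C=C[C@@](C)(O[Si](CC)(CC)CC)CC[C@H]1[C@](C)(CCC=C(C)C)[C@@H](Br)CCC1=O | intermediate
13 | (1R,2S,3S,4S)‑4‑bromo‑1,3‑dimethyl‑3‑(4‑methylpent‑3‑en‑1‑yl)‑2‑[(3S)‑3‑methyl‑3‑(triethylsilyloxy)pent‑4‑en‑1‑yl]cyclohexan‑1‑ol | C=C[C@@](C)(O[Si](CC)(CC)CC)CC[C@H]1[C@](C)(CCC=C(C)C)[C@@H](Br)CC[C@@]1(C)O | intermediate
14 | (1R,2S,3S,4S)‑4‑bromo‑2‑[(3S)‑3‑hydroxy‑3‑methylpent‑4‑en‑1‑yl]‑1,3‑dimethyl‑3‑(4‑methylpent‑3‑en‑1‑yl)cyclohexan‑1‑ol | C=C[C@@](C)(O)CC[C@H]1[C@](C)(CCC=C(C)C)[C@@H](Br)CC[C@@]1(C)O | target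

**Totals**
Total step count: 8. Longest linear sequence: 6 steps (1 → 2 → 4 → 9 → 11 → 12 → 14, or equally 5 → 6 → 7 → 9 → 11 → 12 → 14).

**Three steps most likely to fail**

Step 6 (ring closure). Risks are Lewis‑acid rearrangement of the epoxide, and a non‑chair pathway or a wrong enol ether geometry giving the C2 epimer. C2 cannot be corrected later, because the two C2 epimers of the ketone are close in energy. The fallback sets out from 2 and comes back at 14; it makes the nucleophile a cyclic enol ether and installs bromine during ring closure.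
- 2 is olefinated as in step 2 to 3, and acidic work‑up instead of silylation gives (6S)‑6‑hydroxy‑6‑methyloct‑7‑en‑2‑one F2.
- The hemiketal of F2 is dehydrated (MsCl, Et3N) to (2S)‑2‑ethenyl‑2,6‑dimethyl‑3,4‑dihydro‑2H‑pyran F3, in which the former tertiary hydroxyl is the ring oxygen and the enol ether geometry is locked.
- Commercial geraniol is epoxidised (Ti(OiPr)4, D‑(−)‑diethyl tartrate, t‑BuOOH) to [(2R,3R)‑3‑methyl‑3‑(4‑methylpent‑3‑en‑1‑yl)oxiran‑2‑yl]methanol F4 and converted (I2, PPh3, imidazole) into (2S,3R)‑2‑(iodomethyl)‑3‑methyl‑3‑(4‑methylpent‑3‑en‑1‑yl)oxirane F5.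
- Metalation of F3 (s‑BuLi, KOtBu) and alkylation with F5 give (2S)‑2‑ethenyl‑2‑methyl‑6‑{2‑[(2R,3R)‑3‑methyl‑3‑(4‑methylpent‑3‑en‑1‑yl)oxiran‑2‑yl]ethyl}‑3,4‑dihydro‑2H‑pyran F6.
- Li2NiBr4 opens the epoxide at the secondary carbon with inversion to the bromohydrin (3S,4R)‑3‑bromo‑1‑[(2S)‑2‑ethenyl‑2‑methyl‑3,4‑dihydro‑2H‑pyran‑6‑yl]‑4,8‑dimethylnon‑7‑en‑4‑ol F7.
- BF3·OEt2 at −78 °C ionises the tertiary carbinol through the bromonium ion, which the cyclic enol ether opens at the tertiary carbon in an all‑equatorial chair. Aqueous work‑up gives (2S,3S,4S)‑4‑bromo‑2‑[(3S)‑3‑hydroxy‑3‑methylpent‑4‑en‑1‑yl]‑3‑methyl‑3‑(4‑methylpent‑3‑en‑1‑yl)cyclohexan‑1‑one F8.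
- Excess MeMgBr converts F8 directly into 14.

Step 7 (SN2 at a neopentyl‑type secondary carbon). Risks are elimination or methyl shift. The fallback sets out from 11 and comes back at 13; it reverses the order of the last two bond formations. MeMgBr adds to 11 (equatorial attack, as in step 8) to give (1R,2S,3S,4R)‑1,3‑dimethyl‑3‑(4‑methylpent‑3‑en‑1‑yl)‑2‑[(3S)‑3‑methyl‑3‑(triethylsilyloxy)pent‑4‑en‑1‑yl]cyclohexane‑1,4‑diol F9. The axial secondary hydroxyl of F9 is then displaced (CBr4, PPh3) next to an unreactive tertiary carbinol. This removes the enolisable γ‑bromo ketone from the sequence and gives 13.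

Step 5 (site of metalation, and alkylation versus attack on the epoxide). The fallback sets out from 2 and 7 and comes back at 9; it generates the allyl anion by tin–lithium exchange instead of C–H metalation. The ylide from MeOCH2PPh3Cl is alkylated with Bu3SnCH2I instead of MeI. Wittig reaction with 2 and silylation as in step 2 give the allylstannane triethyl{[(3S)‑7‑methoxy‑3‑methyl‑8‑(tributylstannyl)octa‑1,6‑dien‑3‑yl]oxy}silane F1. n‑BuLi then releases the 2‑methoxyallyl anion regiospecifically, and alkylation with 7 returns to 9.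

**Further compounds**
F1 | step 5 | triethyl{[(3S)‑7‑methoxy‑3‑methyl‑8‑(tributylstannyl)octa‑1,6‑dien‑3‑yl]oxy}silane | C=C[C@@](C)(O[Si](CC)(CC)CC)CCC=C(OC)C[Sn](CCCC)(CCCC)CCCC
F2 | step 6 | (6S)‑6‑hydroxy‑6‑methyloct‑7‑en‑2‑one | C=C[C@@](C)(O)CCCC(C)=O
F3 | step 6 | (2S)‑2‑ethenyl‑2,6‑dimethyl‑3,4‑dihydro‑2H‑pyran | C=C[C@]1(C)CCC=C(C)O1
F4 | step 6 | [(2R,3R)‑3‑methyl‑3‑(4‑methylpent‑3‑en‑1‑yl)oxiran‑2‑yl]methanol | OC[C@H]1O[C@]1(C)CCC=C(C)C
F5 | step 6 | (2S,3R)‑2‑(iodomethyl)‑3‑methyl‑3‑(4‑methylpent‑3‑en‑1‑yl)oxirane | IC[C@H]1O[C@]1(C)CCC=C(C)C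
F6 | step 6 | (2S)‑2‑ethenyl‑2‑methyl‑6‑{2‑[(2R,3R)‑3‑methyl‑3‑(4‑methylpent‑3‑en‑1‑yl)oxiran‑2‑yl]ethyl}‑3,4‑dihydro‑2H‑pyran | C=C[C@]1(C)CCC=C(CC[C@H]2O[C@]2(C)CCC=C(C)C)O1
F7 | step 6 | (3S,4R)‑3‑bromo‑1‑[(2S)‑2‑ethenyl‑2‑methyl‑3,4‑dihydro‑2H‑pyran‑6‑yl]‑4,8‑dimethylnon‑7‑en‑4‑ol | C=C[C@]1(C)CCC=C(CC[C@H](Br)[C@](C)(O)CCC=C(C)C)O1
F8 | step 6 | (2S,3S,4S)‑4‑bromo‑2‑[(3S)‑3‑hydroxy‑3‑methylpent‑4‑en‑1‑yl]‑3‑methyl‑3‑(4‑methylpent‑3‑en‑1‑yl)cyclohexan‑1‑one | C=C[C@@](C)(O)CC[C@H]1[C@](C)(CCC=C(C)C)[C@@H](Br)CCC1=O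
F9 | step 7 | (1R,2S,3S,4R)‑1,3‑dimethyl‑3‑(4‑methylpent‑3‑en‑1‑yl)‑2‑[(3S)‑3‑methyl‑3‑(triethylsilyloxy)pent‑4‑en‑1‑yl]cyclohexane‑1,4‑diol | C=C[C@@](C)(O[Si](CC)(CC)CC)CC[C@H]1[C@](C)(CCC=C(C)C)[C@H](O)CC[C@@]1(C)O
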